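The amounts came first: the flask held 10 mM of starting material, 0.93 µM of enzyme and 0.21 µM of impurity, so the impurity stood at 22.6 % of the enzyme charge.

| setting | cedar | alder | ash | flask |
|---|---|---|---|---|
| starting material | 6.7 mM | 15 mM | 10 mM | 10 mM |
| enzyme | 0.93 µM | 0.93 µM | 1.9 µM | 0.93 µM |
| impurity | 0.21 µM | 0.21 µM | 0.21 µM | 0.21 µM |
| remark | run made earlier | run made earlier | run made earlier |  |

| run | time / min | product / % | starting material / % |
|---|---|---|---|
| cedar | 0.833 | 31.9 | 67.0 |
| cedar | 1.50 | 48.8 | 52.1 |
| cedar | 2.50 | 62.1 | 36.9 |
| cedar | 3.00 | 66.8 | 33.7 |
| alder | 0.250 | 13.9 | 84.7 |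
| alder | 0.500 | 28.0 | 73.9 |
| alder | 1.33 | 55.5 | 43.0 |
| alder | 3.00 | 78.7 | 21.6 |
| ash | 0.833 | 61.8 | 36.5 |
| ash | 1.50 | 77.6 | 23.6 |
| ash | 2.50 | 85.1 | 14.7 |
| ash | 3.00 | 87.0 | 12.4 |

(each reading ± 0.5 percentage points)

* factor on the rate of making product when 30 % of the starting material are converted if enzyme is charged twice over
* factor on the rate when 30 % of the starting material are converted if enzyme is charged at 5.0 µM instead

- steps thought possible: starting material + enzyme -> product + enzyme; enzyme + impurity -> spent catalyst

I wanted the factors without a rate law. Both questions keep the starting material at 10 mM and look at 30 % conversion, so its concentration was the same on both sides of each ratio, and any order in it cancelled. What remained was enzyme, and I took the rate as proportional to it. Spent catalyst has no part in the product step, and I assumed that the impurity step ended early, with impurity as the limiting reagent. What it leaves free I called the working enzyme, the enzyme charge minus the impurity charge: 0.720 µM in the flask.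

That needed a test. If the rate goes roughly as the square of the starting material, the inverse of its concentration climbs steadily, at a pace that measures enzyme. Between 0.833 min and 3.00 min, ash climbed 2.42 times as fast as cedar, a reading with its scatter. The charges stood at 2.04 to one and the working enzymes at 2.35 to one, and the reading lay nearer the second. Cedar and ash differ in starting material too, so this test stands on that square.

For the flask I reckoned 2.29 on doubling and 6.65 at 5.0 µM. The forecast gave the same, 2.29 and 6.65, and said of the ash excess: “it matches titration of enzyme by the impurity”.

The simulation gave 2.29 and 6.65.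

    starting material + enzyme → product + enzyme, rate k1*[starting material]^2*[enzyme]/(1 + ([starting material]/Kh1)^2) (12.0 mM, k = 2.50 × 10⁶ L² mol⁻² s⁻¹)
    enzyme + impurity → spent catalyst (k = 4.00 × 10⁶ L mol⁻¹ s⁻¹)

With the impurity as charged, capture ran at 50 min⁻¹ per enzyme in the flask, a time of 0.0200 min, far shorter than the 0.769 min by which half the product-making up to 3.00 min was done. Spent catalyst in the flask stood at 22.6 % of the catalyst after 0.300 min and at 22.6 % after 3.00 min, with 0 % of the impurity left at that later time. At 30 % conversion enzyme was 77.4 % of the catalyst in the flask, and the working enzyme over the charge gives 77.4 %. The same subtraction at 5.0 µM gives 95.8 %, against 95.8 % of the catalyst as enzyme at the same conversion in that run.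

(All runs stem from a simulated flask from invented constants; the scatter is artificial.)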